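Ring A (C1 butanoyl, C2 OH, C3 methyl, C4 OH, C5 bridge CH2, C6 OH) is cut at C1–C2 and C5–C6. The C2–C5 arc, with two oxygens, the methyl and the arm to ring B, is a 1-methoxy-1,3-bis(trimethylsilyloxy)diene; C6–C1, with the third oxygen and the butanoyl group, is a benzyloxy ynone. One polarised [4+2] addition with loss of methanol builds the hexasubstituted ring, exploiting the alternating O2/O4/O6 pattern with the acyl carbon between O2 and O6. The diene comes from a ring B aldehyde and a keto ester dianion; ring B keeps one free CH for the final propanoylation.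

Key step: step 9

Remark on the chemistry: the target is achiral; the stereocentres that appear in 8, 9 and 19 are left unspecified (racemic or diastereomeric mixtures) because all of them are destroyed before ring A is complete.

Step 1
Reactants: 1 2,4,6-trihydroxytoluene
Product: 3 2,4,6-trihydroxy-3-methylbenzaldehyde, via iminium chloride 2 (not isolated)
Conditions: POCl3, DMF, EtOAc, 0 °C to rt; then H2O, 60 °C
Reagents that add atoms: N,N-dimethylformamide CN(C)C=O; water O
Why: Vilsmeier–Haack formylation of a phloroglucinol, in which the two free ring carbons of 1 are equivalent by symmetry and the iminium group of 2 deactivates the ring against a second attack before hydrolysis releases the aldehyde.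

Step 2
Reactants: 3 2,4,6-trihydroxy-3-methylbenzaldehyde
Product: 4 4,6-bis(benzyloxy)-2-hydroxy-3-methylbenzaldehyde
Conditions: BnBr (2.1 equiv), K2CO3, DMF, 0 °C to rt
Reagents that add atoms: benzyl bromide BrCc1ccccc1
Why: Williamson ether synthesis in which the para hydroxyl (most acidic, not hydrogen-bonded) and the ortho hydroxyl next to the ring CH react first, while the hydroxyl wedged between the formyl and methyl groups, held in a strong hydrogen bond to the carbonyl, should remain.

Step 3
Reactants: 4 4,6-bis(benzyloxy)-2-hydroxy-3-methylbenzaldehyde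
Product: 5 4,6-bis(benzyloxy)-2-methoxy-3-methylbenzaldehyde
Conditions: MeI, K2CO3, DMF, 40 °C
Reagents that add atoms: iodomethane CI
Why: Williamson O-methylation of the one remaining, chelated phenol under slightly forcing conditions, with no other nucleophilic site left in the molecule.

Step 4
Reactants: 5 4,6-bis(benzyloxy)-2-methoxy-3-methylbenzaldehyde; 6 methyl 2-methyl-3-oxobutanoate
Product: 8 methyl 5-[4,6-bis(benzyloxy)-2-methoxy-3-methylphenyl]-5-hydroxy-2-methyl-3-oxopentanoate, via sodium lithium dianion 7 (not isolated)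
Conditions: 6, NaH, THF, 0 °C; n-BuLi, 0 °C; then 5, −78 °C; aq NH4Cl
Reagents that add atoms: none
Why: Aldol addition of a β-keto ester dianion, which reacts at its more basic terminal carbon; the two new stereocentres are not controlled and need not be, since the carbinol carbon is reduced in step 5 and the α-carbon becomes trigonal in step 6.

Step 5
Reactants: 8 methyl 5-[4,6-bis(benzyloxy)-2-methoxy-3-methylphenyl]-5-hydroxy-2-methyl-3-oxopentanoate
Product: 9 methyl 5-[4,6-bis(benzyloxy)-2-methoxy-3-methylphenyl]-2-methyl-3-oxopentanoate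
Conditions: Et3SiH (3 equiv), CF3CO2H (5 equiv), CH2Cl2, −20 to 0 °C
Reagents that add atoms: none
Why: Ionic hydrogenation of a benzylic alcohol, in which the 2,4,6-trioxygenated ring makes the benzylic cation form readily and the silane traps it, while the aliphatic ketone, the ester and the aryl benzyl ethers are inert at this temperature.

Step 6
Reactants: 9 methyl 5-[4,6-bis(benzyloxy)-2-methoxy-3-methylphenyl]-2-methyl-3-oxopentanoate
Product: 11 (1Z,3Z)-1-methoxy-2-methyl-1,3-bis(trimethylsilyloxy)-5-[4,6-bis(benzyloxy)-2-methoxy-3-methylphenyl]penta-1,3-diene, via mono-silyl enol ether 10 (not isolated)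
Conditions: Me3SiCl, Et3N, toluene, rt; filter, concentrate; then LiN(i-Pr)2, THF, −78 °C; Me3SiCl, −78 to 0 °C; used crude
Reagents that add atoms: chlorotrimethylsilane C[Si](C)(C)Cl
Why: O-silylation of the keto ester to the β-silyloxy enoate, then γ-deprotonation and O-silylation of the dienolate, is the standard preparation of 1-alkoxy-1,3-bis(silyloxy)dienes; the 3Z geometry (arm to ring B pointing outward) is the expected kinetic outcome and the one needed for cycloaddition, and the ketene acetal geometry is lost later.

Step 7
Reactants: 12 benzyl alcohol; 13 trichloroethylene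
Product: 15 {[(E)-1,2-dichloroethenyl]oxy}methylbenzene, via potassium benzyl oxide 14 (not isolated)
Conditions: KH, THF, 0 °C; then 13, −50 °C to rt
Reagents that add atoms: none
Why: Base-mediated elimination–addition on trichloroethylene, a net vinylic substitution of chloride by the alkoxide, in which anti addition gives the E dichlorovinyl ether.

Step 8
Reactants: 15 {[(E)-1,2-dichloroethenyl]oxy}methylbenzene; 16 butanoyl chloride
Product: 18 1-(benzyloxy)hex-1-yn-3-one, via lithium benzyloxyacetylide 17 (not isolated)
Conditions: n-BuLi (2.0 equiv), THF, −78 °C; then added to 16 (1.5 equiv), THF, −78 °C; pH 7 buffer, cold work-up; kept below 0 °C and used at once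
Reagents that add atoms: none
Why: Dehydrochlorination and lithium–chlorine exchange give the alkoxyacetylide, and its acylation by inverse addition to an acid chloride stops at the ketone because the product, an alkoxy-conjugated ynone, is far less electrophilic at carbonyl than the acid chloride.

Step 9
Reactants: 11 (1Z,3Z)-1-methoxy-2-methyl-1,3-bis(trimethylsilyloxy)-5-[4,6-bis(benzyloxy)-2-methoxy-3-methylphenyl]penta-1,3-diene; 18 1-(benzyloxy)hex-1-yn-3-one
Product: 21 1-[2-(benzyloxy)-3-{[4,6-bis(benzyloxy)-2-methoxy-3-methylphenyl]methyl}-4,6-dihydroxy-5-methylphenyl]butan-1-one, via cyclohexadiene cycloadduct 19 (not isolated), via aryl bis-silyl ether 20 (not isolated)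
Conditions: 18 (1.5 equiv), Me3SiOTf (0.2 equiv), 2,6-di-tert-butyl-4-methylpyridine (0.2 equiv), CH2Cl2, 4 Å molecular sieves, −78 to −20 °C; then 1 M HCl, THF, 0 °C to rt
Reagents that add atoms: none
Why: Proposed new method: silylation of the ynone carbonyl by Me3SiOTf places the positive charge on the benzyloxy-bearing alkyne carbon (future C6 of ring A), the diene attacks it through its bridge-bearing terminus (future C5), and the resulting silyl allenol ether closes through the butanoyl-bearing carbon (future C1) onto the O-silylated ester carbon (future C2), so the two new bonds are those of a polarised, asynchronous Diels–Alder addition; the closest known reaction is the thermal [4+2] addition and aromatisation of 1-alkoxy-1,3-bis(silyloxy)dienes with alkynyl ketones and propiolates to give resorcinols, and the Lewis acid is proposed because the benzyloxy group makes this ynone a weaker dienophile. Ring A is closed by intermolecular [4+2] annulation of the four diene carbons onto the two alkyne carbons; in the stepwise limit the second bond forms by 6-exo-trig attack of the allenol ether carbon on the oxocarbenium carbon. Cycloadduct 19 is a 1,4-cyclohexadiene whose mixed ketal carbon loses methanol together with the hydrogen on C5, giving the aromatic bis-silyl ether 20, which dilute acid hydrolyses to 21. No stereocentre survives. Only regiocontrol is needed: the donor oxygens make the bridge-bearing terminus the nucleophilic end of the diene and the carbonyl makes the benzyloxy carbon the electrophilic end of the ynone, so the butanoyl group should end up between two oxygens, and the 2-methyl and 3-silyloxy groups bias the diene towards the cisoid conformer needed for closure.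

Step 10
Reactants: 21 1-[2-(benzyloxy)-3-{[4,6-bis(benzyloxy)-2-methoxy-3-methylphenyl]methyl}-4,6-dihydroxy-5-methylphenyl]butan-1-one
Product: 23 1-[2-(benzyloxy)-3-{[4,6-bis(benzyloxy)-2-methoxy-3-methyl-5-propanoylphenyl]methyl}-4,6-dihydroxy-5-methylphenyl]butan-1-one, via tripropanoyl intermediate 22 (not isolated)
Conditions: EtCO2H (6 equiv), (CF3CO)2O (6 equiv), CH2Cl2, 0 °C to rt; concentrate; then K2CO3 (2.2 equiv), MeOH, rt
Reagents that add atoms: propanoic acid CCC(=O)O
Why: Friedel–Crafts acylation by a mixed carboxylic trifluoroacetic anhydride can only go to the single free carbon of the trialkoxy ring B because ring A has none, the two ring A phenols are esterified in passing (which also deactivates ring A and protects the bridge), and methanolysis returns them.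

Step 11
Reactants: 23 1-[2-(benzyloxy)-3-{[4,6-bis(benzyloxy)-2-methoxy-3-methyl-5-propanoylphenyl]methyl}-4,6-dihydroxy-5-methylphenyl]butan-1-one
Product: 24 1-[3-{[4,6-dihydroxy-2-methoxy-3-methyl-5-propanoylphenyl]methyl}-2,4,6-trihydroxy-5-methylphenyl]butan-1-one
Conditions: H2 (1 atm), Pd/C, EtOAc/MeOH, rt
Reagents that add atoms: none
Why: Catalytic hydrogenolysis of the three aryl benzyl ethers under neutral conditions should leave the hydrogen-bonded aryl ketones, the methyl ether and the diarylmethane bridge untouched.

Compound list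
1 | 2,4,6-trihydroxytoluene | Cc1c(O)cc(O)cc1O | starting material
2 | N-[(2,4,6-trihydroxy-3-methylphenyl)methylidene]-N-methylmethanaminium chloride | C[N+](C)=Cc1c(O)cc(O)c(C)c1O.[Cl-] | intermediate
3 | 2,4,6-trihydroxy-3-methylbenzaldehyde | O=Cc1c(O)cc(O)c(C)c1O | intermediate
4 | 4,6-bis(benzyloxy)-2-hydroxy-3-methylbenzaldehyde | O=Cc1c(OCc2ccccc2)cc(OCc2ccccc2)c(C)c1O | intermediate
5 | 4,6-bis(benzyloxy)-2-methoxy-3-methylbenzaldehyde | O=Cc1c(OCc2ccccc2)cc(OCc2ccccc2)c(C)c1OC | intermediate
6 | methyl 2-methyl-3-oxobutanoate (racemic) | COC(=O)C(C)C(C)=O | starting material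
7 | sodium lithium dianion of methyl 2-methyl-3-oxobutanoate | [Na+].[Li+].C=C([O-])C(C)=C([O-])OC | intermediate
8 | methyl 5-[4,6-bis(benzyloxy)-2-methoxy-3-methylphenyl]-5-hydroxy-2-methyl-3-oxopentanoate (mixture of diastereomers) | COC(=O)C(C)C(=O)CC(O)c1c(OCc2ccccc2)cc(OCc2ccccc2)c(C)c1OC | intermediate
9 | methyl 5-[4,6-bis(benzyloxy)-2-methoxy-3-methylphenyl]-2-methyl-3-oxopentanoate (racemic) | COC(=O)C(C)C(=O)CCc1c(OCc2ccccc2)cc(OCc2ccccc2)c(C)c1OC | intermediate
10 | methyl 5-[4,6-bis(benzyloxy)-2-methoxy-3-methylphenyl]-2-methyl-3-(trimethylsilyloxy)pent-2-enoate (E/Z mixture) | COC(=O)C(C)=C(CCc1c(OCc2ccccc2)cc(OCc2ccccc2)c(C)c1OC)O[Si](C)(C)C | intermediate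
11 | (1Z,3Z)-1-methoxy-2-methyl-1,3-bis(trimethylsilyloxy)-5-[4,6-bis(benzyloxy)-2-methoxy-3-methylphenyl]penta-1,3-diene | CO/C(O[Si](C)(C)C)=C(C)/C(O[Si](C)(C)C)=C/Cc1c(OCc2ccccc2)cc(OCc2ccccc2)c(C)c1OC | intermediate
12 | benzyl alcohol | OCc1ccccc1 | starting material
13 | trichloroethylene | ClC=C(Cl)Cl | starting material
14 | potassium benzyl oxide | [K+].[O-]Cc1ccccc1 | intermediate
15 | {[(E)-1,2-dichloroethenyl]oxy}methylbenzene | Cl/C=C(/Cl)OCc1ccccc1 | intermediate
16 | butanoyl chloride | CCCC(Cl)=O | starting material
17 | lithium (benzyloxy)acetylide | [Li+].[C-]#COCc1ccccc1 | intermediate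
18 | 1-(benzyloxy)hex-1-yn-3-one | CCCC(=O)C#COCc1ccccc1 | intermediate
19 | 1-[2-(benzyloxy)-3-{[4,6-bis(benzyloxy)-2-methoxy-3-methylphenyl]methyl}-6-methoxy-5-methyl-4,6-bis(trimethylsilyloxy)cyclohexa-1,4-dien-1-yl]butan-1-one (stereocentres unspecified) | CCCC(=O)C1=C(OCc2ccccc2)C(Cc2c(OCc3ccccc3)cc(OCc3ccccc3)c(C)c2OC)C(O[Si](C)(C)C)=C(C)C1(OC)O[Si](C)(C)C | intermediate
20 | 1-[2-(benzyloxy)-3-{[4,6-bis(benzyloxy)-2-methoxy-3-methylphenyl]methyl}-5-methyl-4,6-bis(trimethylsilyloxy)phenyl]butan-1-one | CCCC(=O)c1c(O[Si](C)(C)C)c(C)c(O[Si](C)(C)C)c(Cc2c(OCc3ccccc3)cc(OCc3ccccc3)c(C)c2OC)c1OCc1ccccc1 | intermediate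
21 | 1-[2-(benzyloxy)-3-{[4,6-bis(benzyloxy)-2-methoxy-3-methylphenyl]methyl}-4,6-dihydroxy-5-methylphenyl]butan-1-one | CCCC(=O)c1c(O)c(C)c(O)c(Cc2c(OCc3ccccc3)cc(OCc3ccccc3)c(C)c2OC)c1OCc1ccccc1 | intermediate
22 | 5-(benzyloxy)-4-{[4,6-bis(benzyloxy)-2-methoxy-3-methyl-5-propanoylphenyl]methyl}-6-butanoyl-2-methyl-1,3-phenylene dipropanoate | CCCC(=O)c1c(OC(=O)CC)c(C)c(OC(=O)CC)c(Cc2c(OCc3ccccc3)c(C(=O)CC)c(OCc3ccccc3)c(C)c2OC)c1OCc1ccccc1 | intermediate
23 | 1-[2-(benzyloxy)-3-{[4,6-bis(benzyloxy)-2-methoxy-3-methyl-5-propanoylphenyl]methyl}-4,6-dihydroxy-5-methylphenyl]butan-1-one | CCCC(=O)c1c(O)c(C)c(O)c(Cc2c(OCc3ccccc3)c(C(=O)CC)c(OCc3ccccc3)c(C)c2OC)c1OCc1ccccc1 | intermediate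
24 | 1-[3-{[4,6-dihydroxy-2-methoxy-3-methyl-5-propanoylphenyl]methyl}-2,4,6-trihydroxy-5-methylphenyl]butan-1-one | CCCC(=O)c1c(O)c(C)c(O)c(Cc2c(O)c(C(=O)CC)c(O)c(C)c2OC)c1O | target

Total step count: 11. Longest linear sequence: 9 steps (steps 1 to 6, then 9, 10 and 11); the ynone branch (steps 7 and 8) joins at step 9.

Steps most likely to fail

Step 9 (proposed new method). The diene may add to the carbonyl carbon instead of the benzyloxy-bearing alkyne carbon, the activated alkynyl benzyl ether may ionise with loss of its benzyl group, the diene may be protodesilylated, or the sequence may stop after the first C–C bond without ring closure. The fallback abandons the annulation and uses established acylphloroglucinol chemistry, setting out from 1 and 16 and returning at 24. Friedel–Crafts acylation of 1 with butanoyl chloride 16 (AlCl3, PhNO2) should give 1-(2,4,6-trihydroxy-3-methylphenyl)butan-1-one F1, and a Mannich reaction at its only free ring carbon (aqueous formaldehyde, dimethylamine, EtOH) should give 1-{3-[(dimethylamino)methyl]-2,4,6-trihydroxy-5-methylphenyl}butan-1-one F2. In parallel, acylation of 1 with propanoyl chloride (AlCl3, PhNO2) should give 1-(2,4,6-trihydroxy-3-methylphenyl)propan-1-one F3, whose most acidic, non-chelated para hydroxyl is methylated (Me2SO4, one equivalent, K2CO3, acetone) to 1-(2,6-dihydroxy-4-methoxy-3-methylphenyl)propan-1-one F4. Heating F2 with F4 (dioxane, reflux) should expel dimethylamine to give an ortho-quinone methide of ring A, which the single free ring carbon of F4 captures, giving 24 directly.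

Step 10. The acidic medium may strip benzyl groups or shift them from oxygen to carbon on the electron-rich ring B, cleave the molecule at the methylene bridge, or the acylation may stall at the position flanked by two benzyloxy groups. The fallback reverses the order of the endgame, setting out from 21 and returning at 24. Hydrogenolysis of 21 (H2, Pd/C, EtOAc/MeOH) should give 1-[3-{[4,6-dihydroxy-2-methoxy-3-methylphenyl]methyl}-2,4,6-trihydroxy-5-methylphenyl]butan-1-one F5. This free phenol is then C-acylated at its only free ring carbon by the classical acylphloroglucinol method (propanoic acid, BF3·OEt2, 60 to 80 °C, aqueous work-up), giving 24.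

Step 8. The acetylide may add a second time to the product ketone, and the alkynyl benzyl ether may be hydrated or rearrange thermally during work-up and concentration. The fallback replaces acyl substitution by addition and oxidation, setting out from 15 and returning at 18. Acetylide 17, generated from 15 as before, is added to butanal (THF, −78 °C) to give 1-(benzyloxy)hex-1-yn-3-ol F6, which is oxidised under neutral conditions (MnO2, CH2Cl2, rt) to 18.

Further compounds
F1 | step 9 | 1-(2,4,6-trihydroxy-3-methylphenyl)butan-1-one | CCCC(=O)c1c(O)cc(O)c(C)c1O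
F2 | step 9 | 1-{3-[(dimethylamino)methyl]-2,4,6-trihydroxy-5-methylphenyl}butan-1-one | CCCC(=O)c1c(O)c(CN(C)C)c(O)c(C)c1O
F3 | step 9 | 1-(2,4,6-trihydroxy-3-methylphenyl)propan-1-one | CCC(=O)c1c(O)cc(O)c(C)c1O
F4 | step 9 | 1-(2,6-dihydroxy-4-methoxy-3-methylphenyl)propan-1-one | CCC(=O)c1c(O)cc(OC)c(C)c1O
F5 | step 10 | 1-[3-{[4,6-dihydroxy-2-methoxy-3-methylphenyl]methyl}-2,4,6-trihydroxy-5-methylphenyl]butan-1-one | CCCC(=O)c1c(O)c(C)c(O)c(Cc2c(O)cc(O)c(C)c2OC)c1O
F6 | step 8 | 1-(benzyloxy)hex-1-yn-3-ol (racemic) | CCCC(O)C#COCc1ccccc1
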